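**Retrosynthetic overview**
1. Target ⇒ ester C–O bond (Steglich) and one O-benzyl group: 7-O-benzyl-(2R,3R)-pinobanksin + (S)-2-methylbutanoic acid (from tiglic acid by Ru-catalysed asymmetric hydrogenation).
2. (2R,3R)-Pinobanksin ⇒ C3–OH bond: enzymatic C–H hydroxylation of (S)-pinocembrin by flavanone 3-hydroxylase, a 2-oxoglutarate-dependent non-heme iron dioxygenase.
3. (S)-Pinocembrin ⇒ C2–phenyl bond: Rh-catalysed asymmetric 1,4-addition of phenylboronic acid to 5,7-bis(benzyloxy)chromone.
4. Chromone ⇒ enaminone ring closure of 2-hydroxy-4,6-bis(benzyloxy)acetophenone ⇐ 2',4',6'-trihydroxyacetophenone.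
5. Ring order: rings A and B are bought as benzenoid starting materials; pyranone ring C is the only ring built (step 3), and C2, then C3, are set on the finished ring.

Assumption: the ligand antipodes named are those expected to give the drawn configurations. The sense of induction in step 4 is recalled rather than certain, so it is checked on the first run against (S)-pinocembrin (chiral HPLC, optical rotation) and the other antipode is used if needed.

**Step 1**
Reactants: 1 tiglic acid
Product: 2 (S)-2-methylbutanoic acid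
Conditions: Ru(OAc)2[(S)-H8-BINAP] (0.5 mol%), H2 (1.5–2 atm), MeOH, 15–25 °C
Reagents that add atoms: none
Why: Carboxylate-directed Noyori-type asymmetric hydrogenation with the divalent ruthenium H8-BINAP diacetate adds H2 to one enantioface of the trisubstituted alkene and sets the first stereocentre as S (about 97% ee expected).

**Step 2**
Reactants: 3 2',4',6'-trihydroxyacetophenone
Product: 4 1-[2,4-bis(benzyloxy)-6-hydroxyphenyl]ethan-1-one
Conditions: BnBr (2.05 eq), K2CO3 (2.2 eq), DMF, 0 °C to rt
Reagents that add atoms: benzyl bromide, BrCc1ccccc1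
Why: Williamson ether synthesis stops at the dibenzyl ether because the remaining ortho OH is hydrogen-bonded to the acetyl carbonyl and is the least nucleophilic phenol.

**Step 3**
Reactants: 4 1-[2,4-bis(benzyloxy)-6-hydroxyphenyl]ethan-1-one
Product: 6 5,7-bis(benzyloxy)-4H-chromen-4-one, via enaminone 5 (not isolated)
Conditions: DMF-DMA (3 eq), toluene, 100 °C; evaporate; then 2 M HCl, CH2Cl2, 40 °C
Reagents that add atoms: N,N-dimethylformamide dimethyl acetal, COC(OC)N(C)C
Why: Enaminone chromone synthesis, in which the methyl ketone condenses with the amide acetal and acid then drives intramolecular oxa-Michael addition of the phenol with loss of dimethylamine, leaving the benzyl ethers untouched.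

**Step 4**
Reactants: 6 5,7-bis(benzyloxy)-4H-chromen-4-one; 7 phenylboronic acid (3 eq)
Product: 8 (2S)-5,7-bis(benzyloxy)-2-phenylchroman-4-one
Conditions: [Rh(OH)(cod)]2 (2.5 mol%), (S)-MeO-F12-BIPHEP (5.5 mol%), CH2Cl2/H2O 10:1, 40 °C
Reagents that add atoms: none
Why: Hayashi–Miyaura asymmetric 1,4-addition, in which the phenyl–rhodium species (monovalent rhodium, electron-poor atropisomeric bisphosphine) inserts the chromone C2=C3 bond on one enantioface and water protonates the rhodium enolate, setting C2 as S under near-neutral conditions that avoid ring opening.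

**Step 5**
Reactants: 8 (2S)-5,7-bis(benzyloxy)-2-phenylchroman-4-one
Product: 9 (S)-pinocembrin [(2S)-5,7-dihydroxy-2-phenylchroman-4-one]
Conditions: H2 (1 atm), 10% Pd/C, EtOAc/MeOH 1:1, rt
Reagents that add atoms: none
Why: Neutral heterogeneous hydrogenolysis of the two benzyl aryl ethers frees the phenols the enzyme needs, and without base there is no retro-oxa-Michael racemisation at C2.

**Step 6**
Reactants: 9 (S)-pinocembrin
Product: 10 (2R,3R)-pinobanksin [(2R,3R)-3,5,7-trihydroxy-2-phenylchroman-4-one]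
Conditions: recombinant flavanone 3-hydroxylase (E. coli whole cells or cell-free extract), disodium 2-oxoglutarate (2 eq), FeSO4 (cat.), sodium ascorbate, catalase, air, KH2PO4/K2HPO4 buffer pH 7.0, 5% DMSO, 28 °C
Reagents that add atoms: dioxygen, O=O
Why: Enzymatic C–H hydroxylation by a 2-oxoglutarate-dependent non-heme iron dioxygenase, which accepts the 2S flavanone and delivers OH to C3 with retention on the face anti to the 2-phenyl group, setting C3 as R (2,3-trans) without the ring opening that plagues enolate oxidations of flavanones.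

**Step 7**
Reactants: 10 (2R,3R)-pinobanksin
Product: 11 (2R,3R)-7-(benzyloxy)-3,5-dihydroxy-2-phenylchroman-4-one
Conditions: BnBr (1.05 eq), K2CO3 (1.1 eq), acetone, rt, N2
Reagents that add atoms: benzyl bromide, BrCc1ccccc1
Why: Williamson etherification under weak base selects the most acidic 7-OH (para to the carbonyl-bearing carbon), since the 5-OH is locked in a hydrogen bond to C4=O and the 3-OH is a far less acidic secondary alcohol.

**Step 8**
Reactants: 11 (2R,3R)-7-(benzyloxy)-3,5-dihydroxy-2-phenylchroman-4-one; 2 (S)-2-methylbutanoic acid (1.3 eq)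
Product: 12 (2R,3R)-7-(benzyloxy)-5-hydroxy-4-oxo-2-phenylchroman-3-yl (2S)-2-methylbutanoate
Conditions: DCC (1.4 eq), DMAP (0.1 eq), CH2Cl2, 0 °C to rt
Reagents that add atoms: none
Why: Steglich esterification acylates the secondary 3-OH while the chelated 5-OH stays free, and at 0 °C with catalytic DMAP neither the α-stereocentre of the acid nor C2/C3 epimerises.

**Step 9**
Reactants: 12 (2R,3R)-7-(benzyloxy)-5-hydroxy-4-oxo-2-phenylchroman-3-yl (2S)-2-methylbutanoate
Product: 13 (2R,3R)-5,7-dihydroxy-4-oxo-2-phenylchroman-3-yl (2S)-2-methylbutanoate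
Conditions: H2 (1 atm), 10% Pd/C, EtOAc, rt
Reagents that add atoms: none
Why: Neutral hydrogenolysis of the single benzyl aryl ether releases the 7-OH without touching the ester, the ketone or any stereocentre.

**Compound list**
1 | tiglic acid, (E)-2-methylbut-2-enoic acid | C/C=C(\C)C(=O)O | starting material
2 | (S)-2-methylbutanoic acid | CC[C@H](C)C(=O)O | intermediate
3 | 2',4',6'-trihydroxyacetophenone | CC(=O)c1c(O)cc(O)cc1O | starting material
4 | 1-[2,4-bis(benzyloxy)-6-hydroxyphenyl]ethan-1-one | CC(=O)c1c(O)cc(OCc2ccccc2)cc1OCc1ccccc1 | intermediate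
5 | (E)-1-[2,4-bis(benzyloxy)-6-hydroxyphenyl]-3-(dimethylamino)prop-2-en-1-one (enaminone) | CN(C)/C=C/C(=O)c1c(O)cc(OCc2ccccc2)cc1OCc1ccccc1 | intermediate
6 | 5,7-bis(benzyloxy)-4H-chromen-4-one | O=c1ccoc2cc(OCc3ccccc3)cc(OCc3ccccc3)c12 | intermediate
7 | phenylboronic acid | OB(O)c1ccccc1 | starting material
8 | (2S)-5,7-bis(benzyloxy)-2-phenylchroman-4-one | O=C1C[C@@H](c2ccccc2)Oc2cc(OCc3ccccc3)cc(OCc3ccccc3)c12 | intermediate
9 | (S)-pinocembrin, (2S)-5,7-dihydroxy-2-phenylchroman-4-one | O=C1C[C@@H](c2ccccc2)Oc2cc(O)cc(O)c12 | intermediate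
10 | (2R,3R)-pinobanksin, (2R,3R)-3,5,7-trihydroxy-2-phenylchroman-4-one | O[C@H]1C(=O)c2c(O)cc(O)cc2O[C@@H]1c1ccccc1 | intermediate
11 | (2R,3R)-7-(benzyloxy)-3,5-dihydroxy-2-phenylchroman-4-one | O[C@H]1C(=O)c2c(O)cc(OCc3ccccc3)cc2O[C@@H]1c1ccccc1 | intermediate
12 | (2R,3R)-7-(benzyloxy)-5-hydroxy-4-oxo-2-phenylchroman-3-yl (2S)-2-methylbutanoate | CC[C@H](C)C(=O)O[C@H]1C(=O)c2c(O)cc(OCc3ccccc3)cc2O[C@@H]1c1ccccc1 | intermediate
13 | (2R,3R)-5,7-dihydroxy-4-oxo-2-phenylchroman-3-yl (2S)-2-methylbutanoate | CC[C@H](C)C(=O)O[C@H]1C(=O)c2c(O)cc(O)cc2O[C@@H]1c1ccccc1 | target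

**Totals**
Total step count: 9. Longest linear sequence: 8 steps (steps 2–9, from 3); step 1 is a one-step side branch that joins at step 8.

**Three steps most likely to fail, with fallbacks**

Step 4 (the electron-rich 5,7-dialkoxychromone is a sluggish acceptor and the ee is substrate-dependent). The fallback sets out from 4 and comes back at 10. Claisen–Schmidt condensation of 4 with benzaldehyde (KOH, EtOH, rt) gives the chalcone (E)-1-[2,4-bis(benzyloxy)-6-hydroxyphenyl]-3-phenylprop-2-en-1-one F1. NaOAc in refluxing EtOH closes it by oxa-Michael addition to racemic 5,7-bis(benzyloxy)-2-phenylchroman-4-one F2. Hydrogenolysis (H2, Pd/C, EtOAc/MeOH) gives racemic pinocembrin F3. The dioxygenase of step 6, which accepts only the 2S enantiomer, then converts that half of F3 into 10 in an enzymatic kinetic resolution. The recovered 2R-flavanone is racemised with a trace of base and recycled.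

Step 6 (enzyme expression level, low substrate solubility and modest volumetric productivity on preparative scale). The fallback sets out from 4 and comes back at 13. Here C2 and C3 are set together by chemical catalysis.
- 4 is protected (NaH, MOMCl, DMF) to 1-[2,4-bis(benzyloxy)-6-(methoxymethoxy)phenyl]ethan-1-one F4.
- Condensation with benzaldehyde (KOH, EtOH) gives the chalcone (E)-1-[2,4-bis(benzyloxy)-6-(methoxymethoxy)phenyl]-3-phenylprop-2-en-1-one F5.
- Juliá–Colonna epoxidation (poly-L-leucine, urea–H2O2, DBU, THF) gives the epoxide [2,4-bis(benzyloxy)-6-(methoxymethoxy)phenyl][(2R,3S)-3-phenyloxiran-2-yl]methanone F6.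
- HCl in MeOH (45 °C) removes the MOM group, and the freed phenol opens the epoxide at the benzylic carbon with inversion to give trans (2R,3R)-5,7-bis(benzyloxy)-3-hydroxy-2-phenylchroman-4-one F7, which is recrystallised to upgrade ee.
- Steglich esterification with 2 (DCC, DMAP) gives (2R,3R)-5,7-bis(benzyloxy)-4-oxo-2-phenylchroman-3-yl (2S)-2-methylbutanoate F8.
- Hydrogenolysis (H2, Pd/C, EtOAc) gives 13.

Step 7 (base sensitivity of the dihydroflavonol: C2 epimerisation through ring opening, air oxidation to the flavonol, over-alkylation). The fallback sets out from 10 and comes back at 13 without any benzyl group. 10 is esterified at both reactive hydroxyls with 2 (2.5 eq, DCC, DMAP, CH2Cl2, 0 °C) to give the diester (2R,3R)-5-hydroxy-3-{[(2S)-2-methylbutanoyl]oxy}-4-oxo-2-phenylchroman-7-yl (2S)-2-methylbutanoate F9, the chelated 5-OH staying free. A lipase (Burkholderia cepacia lipase, n-BuOH, THF, 40 °C) then removes only the phenolic 7-ester by alcoholysis, because lipases cleave unhindered aryl esters much faster than the hindered secondary 3-ester, and 13 is obtained directly.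

**Further compounds**
F1 | step 4 | (E)-1-[2,4-bis(benzyloxy)-6-hydroxyphenyl]-3-phenylprop-2-en-1-one | O=C(/C=C/c1ccccc1)c1c(O)cc(OCc2ccccc2)cc1OCc1ccccc1
F2 | step 4 | racemic 5,7-bis(benzyloxy)-2-phenylchroman-4-one | O=C1CC(c2ccccc2)Oc2cc(OCc3ccccc3)cc(OCc3ccccc3)c12
F3 | step 4 | racemic pinocembrin, 5,7-dihydroxy-2-phenylchroman-4-one | O=C1CC(c2ccccc2)Oc2cc(O)cc(O)c12
F4 | step 6 | 1-[2,4-bis(benzyloxy)-6-(methoxymethoxy)phenyl]ethan-1-one | CC(=O)c1c(OCOC)cc(OCc2ccccc2)cc1OCc1ccccc1
F5 | step 6 | (E)-1-[2,4-bis(benzyloxy)-6-(methoxymethoxy)phenyl]-3-phenylprop-2-en-1-one | O=C(/C=C/c1ccccc1)c1c(OCOC)cc(OCc2ccccc2)cc1OCc1ccccc1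
F6 | step 6 | [2,4-bis(benzyloxy)-6-(methoxymethoxy)phenyl][(2R,3S)-3-phenyloxiran-2-yl]methanone | O=C([C@@H]1O[C@H]1c1ccccc1)c1c(OCOC)cc(OCc2ccccc2)cc1OCc1ccccc1
F7 | step 6 | (2R,3R)-5,7-bis(benzyloxy)-3-hydroxy-2-phenylchroman-4-one | O[C@H]1C(=O)c2c(OCc3ccccc3)cc(OCc3ccccc3)cc2O[C@@H]1c1ccccc1
F8 | step 6 | (2R,3R)-5,7-bis(benzyloxy)-4-oxo-2-phenylchroman-3-yl (2S)-2-methylbutanoate | CC[C@H](C)C(=O)O[C@H]1C(=O)c2c(OCc3ccccc3)cc(OCc3ccccc3)cc2O[C@@H]1c1ccccc1
F9 | step 7 | (2R,3R)-5-hydroxy-3-{[(2S)-2-methylbutanoyl]oxy}-4-oxo-2-phenylchroman-7-yl (2S)-2-methylbutanoate | CC[C@H](C)C(=O)O[C@H]1C(=O)c2c(O)cc(OC(=O)[C@@H](C)CC)cc2O[C@@H]1c1ccccc1
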